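| flask | substrate | gas phase | remark | time |
|---|---|---|---|---|
| larch | 0.82 M (in portions, 4) | 200 mM (held) | run made earlier; portions every 3.0 h |  |
| dusk | 0.41 M (in portions, 4) | 200 mM (held) | the portions of substrate follow each other after 3.0 h, the first at the start | 40 h |
| autumn | 0.41 M (in portions, 4) | 200 mM (held) | the portions of substrate follow each other after 6.0 h, the first at the start | 40 h |
| spring | 0.41 M (in portions, 4) | 200 mM (held) | the portions of substrate follow each other after 12 h, the first at the start | 40 h |
| dawn | 0.41 M (in portions, 4) | 200 mM (held) | the portions of substrate follow each other after 25 h, the first at the start | 40 h |

- larch (time / h: target / %, substrate / %): 3.00: 1, 14; 6.00: 14, 26; 10.0: 28, 53; 12.0: 36, 44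

(standard deviation of a reading: 2 percentage points)

- the earlier runs were read with a standard deviation of 2 percentage points
- at the start none of the gas phase is in solution
- percentages count the whole charge, also what has not yet gone in
- a reading or a percentage of target counts all its forms, free or not
- the concentration of target that is asked is that of its free form alone
- "hardly changes" means that all values lie within two and a half points (for a concentration: within two and a half percent of the largest)

- [target] (only what is free in solution, in the first phase) at the end for dusk, autumn, spring, dawn, in this order
- the course of these numbers from the first flask to the last (hardly changes / falls all the way / rises, then falls / rises all the way / falls, then rises)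

**Opening ledger.** If a mole of substrate is followed through larch, its books hold substrate, target and an unread rest. Substrate is the limiting reagent, since the gas phase is held. In larch the last portion is in by 10.0 h, so from then on the readings can be summed against the whole charge. The larch rest is 19.0% at 10.0 h and 20.0% at 12.0 h.

**Hold-up.** Divided by the substrate read at those times, the larch rest gives a mean ratio of 0.407. This is a reading and carries the scatter of its readings.

**Clearing constant.** Between those times, larch target gains 8 percentage points on a mean substrate of 48.5%. That is a rate constant on substrate of 0.0825 h⁻¹, read from scattered readings. The pool of substrate plus rest is larger than the substrate by the factor 1.41, so the pool clears more slowly, at 0.0586 h⁻¹. This clearing constant is the fraction of the pool turned into target per hour. The reckoning treats it as pseudo-first-order and carries it to the new flasks.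

**Second round.** The first round lets each portion become target. The second round puts the age of each portion back in: a portion of age a keeps the fraction exp(-kp·a) in the pool. Target in all its forms at 40 h then comes to 87.3% of the charge in dusk, 82.5% in autumn and 63.2% in spring. Dawn's third portion is due at 50.0 h, later than the end, so dawn comes to 37.2%. These shares count target in all its forms, as the readings do.

The forecast gives 0.35 M, 0.365 M, 0.35 M and 0.185 M, with the course rises, then falls, and says “Gentler dosing may slightly improve yield”.

The flasks end at 0.0180 M, 0.0181 M, 0.0195 M and 0.0182 M, and the course is rises, then falls.

    gas phase ⇌ dissolved gas, rate k1*(csat - [dissolved gas]) (kL = 0.00440 min⁻¹)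
    substrate + dissolved gas ⇌ target (K = 3.90 M⁻¹, k = 0.0270 M⁻¹ min⁻¹)
    dissolved gas + target → over-reacted product (k = 0.00190 M⁻¹ min⁻¹)
    substrate ⇌ dormant form (K = 0.330, k = 0.00360 min⁻¹)
    crystals ⇌ target, rate k5*(cs5 - [target]) while solid is left; crystals form when [target] > cs5 (solubility = 18.0 mM, k = 0.100 min⁻¹)

**Free ceiling.** Dusk closes its books with 88.6% as target, against 87.3% reckoned at 0.0586 h⁻¹. Yet 84.2% of the dusk charge stands as crystals, and free target is 4.39%. The limit of solubility of target is the largest single effect here: without it, dusk ends at 0.114 M. Dawn repeats the books: 0.0586 h⁻¹ gives 37.2%, and the flask holds 36.9% with 32.5% as crystals. Free target in dawn ends at 0.0182 M, against 0.0602 M without that limit.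

(Readings and results are simulated for an exercise.)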